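**Assumption:** the target has no stereocentres, so no enantioselective step is needed. All three phenols are protected as MOM ethers and released together at the end.

## Retrosynthetic overview
- The target (**1**) comes from global MOM removal of the tris-MOM diaryl ether **2**.
- **2** comes from one Cu-catalysed Ullmann-type C–O coupling of the ring-B phenol **3** with the ring-A aryl bromide **4**. This is the only ring-to-ring bond, and no ring is built by cyclisation.
- **3** is made from 2,5-dimethoxyphenol by MOM protection, para-bromination, Br/Li prenylation, then ortho-lithiation and hydroxylation.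
- **4** is made from 5-bromoresorcinol by bis-MOM protection, then ortho-lithiation and methoxycarbonylation.

## Route

**Step 1**
Reactants: 5 (2,5-dimethoxyphenol); 6 (chloromethyl methyl ether, MOMCl)
Product: 7 (1-(methoxymethoxy)-2,5-dimethoxybenzene)
Conditions: NaH, THF, 0 °C → rt
Reagents that add atoms: MOMCl, ClCOC (adds CH2OCH3)
Why: Williamson-type MOM etherification of the phenoxide. MOM gives a strong ortho-directing group for step 4 and is removed together with the other MOM groups in step 8.

**Step 2**
Reactants: 7; 8 (N-bromosuccinimide)
Product: 9 (1-bromo-2,5-dimethoxy-4-(methoxymethoxy)benzene)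
Conditions: NBS, MeCN, 0 °C → rt
Reagents that add atoms: NBS, O=C1CCC(=O)N1Br (adds Br)
Why: Electrophilic aromatic bromination goes to the position para to OMOM and ortho to OMe. This is the same site that 1,2,4-trimethoxybenzene brominates, and it is where the prenyl group must sit. Bromination is done before prenylation so the alkene is never exposed to NBS.

**Step 3**
Reactants: 9; 10 (prenyl bromide, 1-bromo-3-methylbut-2-ene)
Product: 11 (1-(methoxymethoxy)-2,5-dimethoxy-4-(3-methylbut-2-en-1-yl)benzene)
Conditions: n-BuLi (1.05 equiv), THF, −78 °C; then CuI (10 mol %), 10, −78 °C → rt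
Reagents that add atoms: prenyl bromide, CC(C)=CCBr (adds prenyl)
Why: Br/Li exchange gives the aryllithium, and Cu-catalysed SN2 alkylation with prenyl bromide gives the linear (non-SN2′) prenyl arene.

**Step 4**
Reactants: 11; 12 (hydrogen peroxide)
Product: 3 (2,5-dimethoxy-6-(methoxymethoxy)-3-(3-methylbut-2-en-1-yl)phenol)
Conditions: n-BuLi, THF, −78 → −20 °C; B(OMe)3, −78 °C → rt; then 30% H2O2, 2 M NaOH, 0 °C
Reagents that add atoms: hydrogen peroxide, OO (its oxygen becomes the phenol OH); B(OMe)3, COB(OC)OC, is lost on oxidation
Why: Directed ortho-metalation followed by borylation and oxidation. The only ring C–H flanked by two oxygens (OMOM and OMe) is lithiated, which puts the new phenol O between the OMe and OMOM groups. This sets the 1-OAr/2-OMOM/6-OMe pattern of ring B.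

**Step 5**
Reactants: 13 (5-bromobenzene-1,3-diol, 5-bromoresorcinol); 6 (MOMCl, 2.5 equiv)
Product: 14 (1-bromo-3,5-bis(methoxymethoxy)benzene)
Conditions: MOMCl, i-Pr2NEt, CH2Cl2, 0 °C → rt
Reagents that add atoms: MOMCl, ClCOC (adds two CH2OCH3)
Why: Standard MOM protection of both phenols.

**Step 6**
Reactants: 14; 15 (methyl chloroformate)
Product: 4 (methyl 2-bromo-4,6-bis(methoxymethoxy)benzoate)
Conditions: LDA (1.1 equiv), THF, −78 °C, 1 h; then ClCO2Me, −78 °C → rt
Reagents that add atoms: methyl chloroformate, COC(=O)Cl (adds CO2Me)
Why: Directed ortho-lithiation at the C–H flanked by Br and OMOM, then acylation. LDA is used rather than BuLi to avoid Br/Li exchange. This places the ester ortho to the bromide and ortho to one OMOM, giving the ring-A pattern.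

**Step 7**
Reactants: 3; 4
Product: 2 (methyl 2-[2,5-dimethoxy-6-(methoxymethoxy)-3-prenylphenoxy]-4,6-bis(methoxymethoxy)benzoate)
Conditions: CuI (10 mol %), picolinic acid (20 mol %), K3PO4, DMSO, 90 °C
Reagents that add atoms: none
Why: Ullmann-type (Buchwald) Cu-catalysed diaryl ether synthesis. The ortho-ester activates the aryl bromide, and the picolinate ligand allows coupling of a hindered 2,6-dialkoxyphenol. The ester, MOM groups and prenyl alkene are inert under these conditions.

**Step 8**
Reactants: 2
Product: 1 (target)
Conditions: 2 M HCl, MeOH, 40 °C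
Reagents that add atoms: none (the MOM groups leave as CH2(OMe)2 and only hydrogen is added)
Why: Acidolysis of the three aryl MOM acetals. The 2,6-disubstituted methyl ester is hindered and is also a methyl ester in MeOH, so it is unchanged. There is no free phenol ortho to the prenyl group, so it cannot cyclise to a chromane.

## Compound list
1 | methyl 2,4-dihydroxy-6-(2-hydroxy-3,6-dimethoxy-5-prenylphenoxy)benzoate | COC(=O)c1c(O)cc(O)cc1Oc1c(O)c(OC)cc(CC=C(C)C)c1OC | target
2 | tris-MOM diaryl ether | COC(=O)c1c(OCOC)cc(OCOC)cc1Oc1c(OCOC)c(OC)cc(CC=C(C)C)c1OC | intermediate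
3 | 2,5-dimethoxy-6-(methoxymethoxy)-3-prenylphenol | Oc1c(OCOC)c(OC)cc(CC=C(C)C)c1OC | intermediate
4 | methyl 2-bromo-4,6-bis(methoxymethoxy)benzoate | COC(=O)c1c(Br)cc(OCOC)cc1OCOC | intermediate
5 | 2,5-dimethoxyphenol | COc1ccc(OC)c(O)c1 | starting material
6 | chloromethyl methyl ether (MOMCl) | ClCOC | starting material (reagent)
7 | 1-(methoxymethoxy)-2,5-dimethoxybenzene | COCOc1cc(OC)ccc1OC | intermediate
8 | N-bromosuccinimide | O=C1CCC(=O)N1Br | starting material (reagent)
9 | 1-bromo-2,5-dimethoxy-4-(methoxymethoxy)benzene | COCOc1cc(OC)c(Br)cc1OC | intermediate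
10 | prenyl bromide | CC(C)=CCBr | starting material (reagent)
11 | 1-(methoxymethoxy)-2,5-dimethoxy-4-prenylbenzene | COCOc1cc(OC)c(CC=C(C)C)cc1OC | intermediate
12 | hydrogen peroxide | OO | starting material (reagent)
13 | 5-bromoresorcinol | Oc1cc(O)cc(Br)c1 | starting material
14 | 1-bromo-3,5-bis(methoxymethoxy)benzene | COCOc1cc(Br)cc(OCOC)c1 | intermediate
15 | methyl chloroformate | COC(=O)Cl | starting material (reagent)

**Total steps:** 8. **Longest linear sequence:** 6 (steps 1, 2, 3, 4, 7, 8).

## Three steps most likely to fail
1. **Step 7, the hindered Ullmann coupling.** Both partners carry ortho substituents and the phenol is electron-rich.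
   - Fallback: reverse the polarity. Make the ring-B aryl bromide instead (step 4 with BrCF2CF2Br as the quench in place of B(OMe)3/H2O2). Couple it with methyl 2,6-dihydroxy-4-(PMBO)benzoate, made from methyl 2,4,6-trihydroxybenzoate by selective 4-O-PMB protection. Remove PMB and MOM together with TFA.
2. **Step 6, the regiochemistry of lithiation.** Lithiation at the C–H between the two OMOM groups, or a halogen dance, would give the wrong isomer.
   - Fallback: start from 1-fluoro-3,5-bis(MOMO)benzene, where fluorine directs unambiguously to the C–H between F and OMOM. This gives methyl 2-fluoro-4,6-bis(MOMO)benzoate, which is coupled with **3** by SNAr (Cs2CO3, DMSO) instead of Ullmann coupling.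
3. **Step 4, lithiation and hydroxylation with the prenyl group present.** Lateral (benzylic/allylic) lithiation or poor boronate oxidation could compete with ring lithiation.
   - Fallback: hydroxylate the bromide **9** before prenylation, using LDA/B(OMe)3/H2O2, which has no prenyl protons to compete. Carry the bromophenol through the diaryl ether coupling, then install the prenyl group last by Pd-catalysed coupling of the ring-B aryl bromide with a prenylzinc reagent.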